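**Retrosynthetic overview**
1. Target ⇒ desilylation, malonylation with Meldrum's acid and Ru–BINAP hydrogenation back to the (13E)-allylic alcohol 16; its C14–C15 bond (and the C13–CH3 bond) ⇒ terminal alkyne 13 + Me3Al + formaldehyde.
2. Alkyne 13 ⇒ lactol 11 ⇒ δ-lactone 10. The O8–C13 lactone ring is a temporary third ring: it fixes the C8–O stereocentre, masks the tertiary alcohol and holds C13 at the acid level. 10 ⇒ 3-hydroxy lactone 8 by deoxygenation.
3. 8 ⇒ one epoxide-initiated cationic bicyclization of the acyclic epoxy-diene ester 7: ring A closes first (C4–C5), then ring B (C9–C10), then the lactone ring (O–C8).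
4. 7 ⇒ Sharpless epoxide of the ω-hydroxylated farnesylacetate 5 ⇒ (2E,6E)-farnesyl bromide 1 + tert-butyl acetate 2.
5. Enabling feature: the chain end C12–C13(CH3)H–C14H2–C15H2–O is a reduced 3-methylalk-2-en-1-ol. In 13 the sp carbons C13≡C14 sit two CH2 groups from ring B, so syn-methylalumination puts CH3 on C13 and the metal on terminal C14, which alone then bonds to the formaldehyde carbon C15.

Key step: step 10

Remark: locants follow labdane numbering (C1–C10 decalin; C11–C16 side chain, C16 = methyl on C13; C17 = methyl on C8; C18 = equatorial CH2O on C4; C19 = axial methyl on C4; C20 = methyl on C10). The target belongs to the ent-series; configurations are given as CIP descriptors and in the SMILES. The D-(−)-tartrate in step 3 and the (R)-BINAP in step 11 were chosen by analogy with the known sense of the Sharpless epoxidation of (E)-allylic alcohols and of the Ru–BINAP hydrogenation of geraniol.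

**Step 1**
Reactants: 1 (2E,6E)-farnesyl bromide; 2 tert-butyl acetate
Product: 4 tert-butyl (4E,8E)-5,9,13-trimethyltetradeca-4,8,12-trienoate, via tert-butyl acetate lithium enolate 3 (not isolated)
Conditions: LDA, THF, −78 °C; then 1, THF/DMPU, −78 °C → rt
Reagents that add atoms: none
Why: Ester enolate alkylation (SN2 at the primary allylic bromide), in which the tert-butyl ester suppresses Claisen self-condensation and the E,E-geometry of 1 is untouched.

**Step 2**
Reactants: 4 tert-butyl (4E,8E)-5,9,13-trimethyltetradeca-4,8,12-trienoate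
Product: 5 tert-butyl (4E,8E,12E)-14-hydroxy-5,9,13-trimethyltetradeca-4,8,12-trienoate
Conditions: SeO2 (cat.), t-BuOOH, salicylic acid (cat.), CH2Cl2, rt
Reagents that add atoms: selenium dioxide O=[Se]=O; tert-butyl hydroperoxide CC(C)(C)OO
Why: SeO2 allylic oxidation (ene reaction then [2,3]-sigmatropic shift) should attack the terminal gem-dimethyl alkene, the most electron-rich one, at the methyl group trans to the chain and so give the (E)-allylic alcohol.

**Step 3**
Reactants: 5 tert-butyl (4E,8E,12E)-14-hydroxy-5,9,13-trimethyltetradeca-4,8,12-trienoate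
Product: 6 tert-butyl (4E,8E)-11-[(2R,3R)-3-(hydroxymethyl)-3-methyloxiran-2-yl]-5,9-dimethylundeca-4,8-dienoate
Conditions: Ti(OiPr)4 (cat.), D-(−)-diethyl tartrate (cat.), t-BuOOH, 4 Å MS, CH2Cl2, −20 °C
Reagents that add atoms: tert-butyl hydroperoxide CC(C)(C)OO
Why: Sharpless asymmetric epoxidation of the primary (E)-allylic alcohol, in which the D-(−)-tartrate should deliver oxygen to the face that gives the (2R,3R)-epoxide (future C3 and C4), while the two remote trisubstituted alkenes lack the directing hydroxyl and stay intact.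

**Step 4**
Reactants: 6 tert-butyl (4E,8E)-11-[(2R,3R)-3-(hydroxymethyl)-3-methyloxiran-2-yl]-5,9-dimethylundeca-4,8-dienoate
Product: 7 tert-butyl (4E,8E)-11-[(2R,3R)-3-{[tert-butyl(diphenyl)silyl]oxymethyl}-3-methyloxiran-2-yl]-5,9-dimethylundeca-4,8-dienoate
Conditions: TBDPSCl, imidazole, DMF, 0 °C → rt
Reagents that add atoms: tert-butyl(chloro)diphenylsilane CC(C)(C)[Si](Cl)(c1ccccc1)c1ccccc1
Why: Silylation of the primary alcohol under non-basic conditions avoids Payne rearrangement and gives a bulky ether that should not act as a neighbouring group under Lewis acid and lasts to the final step.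

**Step 5**
Reactants: 7 tert-butyl (4E,8E)-11-[(2R,3R)-3-{[tert-butyl(diphenyl)silyl]oxymethyl}-3-methyloxiran-2-yl]-5,9-dimethylundeca-4,8-dienoate
Product: 8 (3R,4S,5S,8S,9S,10R)-3-hydroxy-18-[tert-butyl(diphenyl)silyl]oxy-14,15,16-trinorlabdan-13,8-olide (trans-decalin δ-lactone, 3-OH equatorial)
Conditions: MeAlCl2, CH2Cl2, −78 → −40 °C; aq. Rochelle salt
Reagents that add atoms: none
Why: Epoxide-initiated cation–olefin bicyclization through a chair–chair fold, in which the C5=C10 alkene opens the activated oxirane at tertiary C4 with inversion (C3 retained, the (E)-CH2OSi group ending equatorial), the (E)-alkenes give the trans ring fusion and 9-H anti to the C10 methyl, and the tert-butyl ester carbonyl traps the C8 cation anti and loses isobutene to give the equatorial C8–O bond of the lactone.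

**Step 6**
Reactants: 8 (3R,4S,5S,8S,9S,10R)-3-hydroxy-18-[tert-butyl(diphenyl)silyl]oxy-14,15,16-trinorlabdan-13,8-olide
Product: 9 the 3-O-(imidazol-1-ylcarbonothioyl) derivative of 8
Conditions: 1,1'-thiocarbonyldiimidazole, DMAP (cat.), ClCH2CH2Cl, 80 °C
Reagents that add atoms: 1,1'-thiocarbonyldiimidazole S=C(n1ccnc1)n1ccnc1
Why: Thioacylation of the hindered secondary alcohol gives the radical precursor for a Barton–McCombie deoxygenation without strong base that could open the lactone.

**Step 7**
Reactants: 9 the 3-O-(imidazol-1-ylcarbonothioyl) derivative of 8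
Product: 10 (4S,5S,8S,9S,10R)-18-[tert-butyl(diphenyl)silyl]oxy-14,15,16-trinorlabdan-13,8-olide
Conditions: n-Bu3SnH, AIBN (cat.), toluene, 110 °C
Reagents that add atoms: none
Why: Barton–McCombie deoxygenation, in which the stannyl radical adds to C=S, the C3–O bond fragments and the secondary C3 radical takes hydrogen from the stannane, while lactone and silyl ether are inert to the radical chain.

**Step 8**
Reactants: 10 (4S,5S,8S,9S,10R)-18-[tert-butyl(diphenyl)silyl]oxy-14,15,16-trinorlabdan-13,8-olide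
Product: 11 (4S,5S,8S,9S,10R)-18-[tert-butyl(diphenyl)silyl]oxy-8,13-epoxy-14,15,16-trinorlabdan-13-ol (lactol, both anomers)
Conditions: DIBAL-H, CH2Cl2, −78 °C; aq. Rochelle salt
Reagents that add atoms: none
Why: Partial reduction of the δ-lactone at low temperature should stop at the tetrahedral aluminate, which gives the lactol on work-up.

**Step 9**
Reactants: 11 (4S,5S,8S,9S,10R)-18-[tert-butyl(diphenyl)silyl]oxy-8,13-epoxy-14,15,16-trinorlabdan-13-ol
Product: 13 (4S,5S,8S,9S,10R)-18-[tert-butyl(diphenyl)silyl]oxy-15,16-dinorlabd-13-yn-8-ol, via ring-opened hydroxy aldehyde 12 (not isolated)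
Conditions: dimethyl (1-diazo-2-oxopropyl)phosphonate, K2CO3, MeOH, 0 °C → rt
Reagents that add atoms: dimethyl (1-diazo-2-oxopropyl)phosphonate (Ohira–Bestmann reagent) CC(=O)C(=[N+]=[N-])P(=O)(OC)OC
Why: Seyferth–Gilbert homologation with the Ohira–Bestmann reagent acts on the open hydroxy-aldehyde tautomer of the lactol and adds C14 as a terminal alkyne carbon under mild base, touching no stereocentre and freeing the tertiary C8–OH.

**Step 10**
Reactants: 13 (4S,5S,8S,9S,10R)-18-[tert-butyl(diphenyl)silyl]oxy-15,16-dinorlabd-13-yn-8-ol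
Product: 16 (4S,5S,8S,9S,10R,13E)-18-[tert-butyl(diphenyl)silyl]oxylabd-13-ene-8,15-diol, via (E)-alkenyldimethylalane 14 (not isolated), via lithium alkenylalanate 15 (not isolated)
Conditions: Me3Al (4 equiv), Cp2ZrCl2 (0.5 equiv), CH2Cl2, 0 °C → rt; evaporate; n-BuLi, THF, −78 → 0 °C; (CH2O)n, 0 °C → rt; aq. Rochelle salt
Reagents that add atoms: trimethylaluminium C[Al](C)C; paraformaldehyde (reacts as formaldehyde) C=O
Why: Cp2ZrCl2 and Me3Al form a methylzirconocene–aluminate pair that adds CH3–metal syn across the terminal alkyne, methyl to internal C13 and metal to terminal C14, and transmetalation gives the (E)-alkenylalane 14; n-BuLi turns it into the more nucleophilic alanate 15, whose alkenyl group adds to formaldehyde with retention of geometry and so forms the C14–C15 bond. The closest known reaction type is the zirconium-catalysed methylalumination of 1-alkynes with formaldehyde capture (Negishi carboalumination), the standard entry to (E)-3-methylalk-2-en-1-ol ends of isoprenoid chains, here applied to an ω-alkynyl tertiary carbinol. No ring is closed in this step; the decalin is complete and the temporary lactone ring has just been opened to expose the alkyne. No sp3 stereocentre is formed; the new stereo-element is the E-geometry of C13=C14, fixed by the syn addition, and it is this geometry that the hydrogenation of step 11 reads to set C13. The step needs regioselectivity (CH3 on C13, metal on C14), secured by the unbranched CH2–C≡C–H terminus, and chemoselectivity, secured by turning the free C8–OH into its aluminium alkoxide with one extra equivalent of Me3Al and by the inertness of the silyl ether. In one flask it should install C16, C15, the C15 oxygen and the trisubstituted alkene, which are all remaining atoms of the target apart from the malonyl unit.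

**Step 11**
Reactants: 16 (4S,5S,8S,9S,10R,13E)-18-[tert-butyl(diphenyl)silyl]oxylabd-13-ene-8,15-diol
Product: 17 (4S,5S,8S,9S,10R,13S)-18-[tert-butyl(diphenyl)silyl]oxylabdane-8,15-diol
Conditions: H2 (100 atm), Ru(OAc)2[(R)-BINAP] (cat.), MeOH, 20 °C
Reagents that add atoms: none
Why: Noyori asymmetric hydrogenation, in which the allylic hydroxyl binds the Ru–(R)-BINAP dicarboxylate and hydrogen is delivered to one face of the (E)-alkene, which by the geraniol to (S)-citronellol sense should give 13S under catalyst control, independent of the remote decalin.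

**Step 12**
Reactants: 17 (4S,5S,8S,9S,10R,13S)-18-[tert-butyl(diphenyl)silyl]oxylabdane-8,15-diol
Product: 18 (4S,5S,8S,9S,10R,13S)-8-hydroxy-18-[tert-butyl(diphenyl)silyl]oxylabdan-15-yl hydrogen malonate
Conditions: Meldrum's acid, toluene, 90 °C
Reagents that add atoms: Meldrum's acid (2,2-dimethyl-1,3-dioxane-4,6-dione) CC1(C)OC(=O)CC(=O)O1
Why: Ring-opening acylation of the alcohol by Meldrum's acid with loss of acetone gives the hydrogen malonate directly, and only the unhindered primary C15–OH should react because the C8–OH is tertiary and the C18 oxygen is silylated.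

**Step 13**
Reactants: 18 (4S,5S,8S,9S,10R,13S)-8-hydroxy-18-[tert-butyl(diphenyl)silyl]oxylabdan-15-yl hydrogen malonate
Product: 19 (4S,5S,8S,9S,10R,13S)-8,18-dihydroxylabdan-15-yl hydrogen malonate (CNP0324566.1)
Conditions: HF·pyridine, THF, 0 °C → rt
Reagents that add atoms: none
Why: Fluoride-mediated Si–O cleavage under acidic conditions should free the C18 hydroxyl without hydrolysing the malonate ester or eliminating the tertiary alcohol.

**Compound list**
1 | (2E,6E)-farnesyl bromide | CC(C)=CCC/C(C)=C/CC/C(C)=C/CBr | starting material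
2 | tert-butyl acetate | CC(=O)OC(C)(C)C | starting material
3 | tert-butyl acetate lithium enolate | C=C(O[Li])OC(C)(C)C | intermediate
4 | tert-butyl (4E,8E)-5,9,13-trimethyltetradeca-4,8,12-trienoate | CC(C)=CCC/C(C)=C/CC/C(C)=C/CCC(=O)OC(C)(C)C | intermediate
5 | tert-butyl (4E,8E,12E)-14-hydroxy-5,9,13-trimethyltetradeca-4,8,12-trienoate | OC/C(C)=C/CC/C(C)=C/CC/C(C)=C/CCC(=O)OC(C)(C)C | intermediate
6 | tert-butyl (4E,8E)-11-[(2R,3R)-3-(hydroxymethyl)-3-methyloxiran-2-yl]-5,9-dimethylundeca-4,8-dienoate | OC[C@@]1(C)O[C@@H]1CC/C(C)=C/CC/C(C)=C/CCC(=O)OC(C)(C)C | intermediate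
7 | tert-butyl (4E,8E)-11-[(2R,3R)-3-{[tert-butyl(diphenyl)silyl]oxymethyl}-3-methyloxiran-2-yl]-5,9-dimethylundeca-4,8-dienoate | CC(C)(C)[Si](c1ccccc1)(c1ccccc1)OC[C@@]2(C)O[C@@H]2CC/C(C)=C/CC/C(C)=C/CCC(=O)OC(C)(C)C | intermediate
8 | (3R,4S,5S,8S,9S,10R)-3-hydroxy-18-[tert-butyl(diphenyl)silyl]oxy-14,15,16-trinorlabdan-13,8-olide | O=C1CC[C@H]2[C@]3(C)CC[C@@H](O)[C@](C)(CO[Si](c4ccccc4)(c4ccccc4)C(C)(C)C)[C@H]3CC[C@]2(C)O1 | intermediate
9 | 3-O-(imidazol-1-ylcarbonothioyl) derivative of 8 | O=C1CC[C@H]2[C@]3(C)CC[C@@H](OC(=S)n4ccnc4)[C@](C)(CO[Si](c4ccccc4)(c4ccccc4)C(C)(C)C)[C@H]3CC[C@]2(C)O1 | intermediate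
10 | (4S,5S,8S,9S,10R)-18-[tert-butyl(diphenyl)silyl]oxy-14,15,16-trinorlabdan-13,8-olide | O=C1CC[C@H]2[C@]3(C)CCC[C@](C)(CO[Si](c4ccccc4)(c4ccccc4)C(C)(C)C)[C@H]3CC[C@]2(C)O1 | intermediate
11 | (4S,5S,8S,9S,10R)-18-[tert-butyl(diphenyl)silyl]oxy-8,13-epoxy-14,15,16-trinorlabdan-13-ol (lactol, both anomers) | OC1CC[C@H]2[C@]3(C)CCC[C@](C)(CO[Si](c4ccccc4)(c4ccccc4)C(C)(C)C)[C@H]3CC[C@]2(C)O1 | intermediate
12 | (4S,5S,8S,9S,10R)-8-hydroxy-18-[tert-butyl(diphenyl)silyl]oxy-14,15,16-trinorlabdan-13-al | O=CCC[C@H]1[C@]2(C)CCC[C@](C)(CO[Si](c3ccccc3)(c3ccccc3)C(C)(C)C)[C@H]2CC[C@]1(C)O | intermediate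
13 | (4S,5S,8S,9S,10R)-18-[tert-butyl(diphenyl)silyl]oxy-15,16-dinorlabd-13-yn-8-ol | C#CCC[C@H]1[C@]2(C)CCC[C@](C)(CO[Si](c3ccccc3)(c3ccccc3)C(C)(C)C)[C@H]2CC[C@]1(C)O | intermediate
14 | (E)-alkenyldimethylalane from 13 (Al on C14, CH3 on C13, C8–O–AlMe2) | C/C(=C\[Al](C)C)CC[C@H]1[C@]2(C)CCC[C@](C)(CO[Si](c3ccccc3)(c3ccccc3)C(C)(C)C)[C@H]2CC[C@]1(C)O[Al](C)C | intermediate
15 | lithium butyl(alkenyl)dimethylalanate from 14 | [Li+].CCCC[Al-](C)(C)/C=C(\C)CC[C@H]1[C@]2(C)CCC[C@](C)(CO[Si](c3ccccc3)(c3ccccc3)C(C)(C)C)[C@H]2CC[C@]1(C)O[Al](C)C | intermediate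
16 | (4S,5S,8S,9S,10R,13E)-18-[tert-butyl(diphenyl)silyl]oxylabd-13-ene-8,15-diol | C/C(=C\CO)CC[C@H]1[C@]2(C)CCC[C@](C)(CO[Si](c3ccccc3)(c3ccccc3)C(C)(C)C)[C@H]2CC[C@]1(C)O | intermediate
17 | (4S,5S,8S,9S,10R,13S)-18-[tert-butyl(diphenyl)silyl]oxylabdane-8,15-diol | C[C@H](CCO)CC[C@H]1[C@]2(C)CCC[C@](C)(CO[Si](c3ccccc3)(c3ccccc3)C(C)(C)C)[C@H]2CC[C@]1(C)O | intermediate
18 | (4S,5S,8S,9S,10R,13S)-8-hydroxy-18-[tert-butyl(diphenyl)silyl]oxylabdan-15-yl hydrogen malonate | C[C@H](CCOC(=O)CC(=O)O)CC[C@H]1[C@]2(C)CCC[C@](C)(CO[Si](c3ccccc3)(c3ccccc3)C(C)(C)C)[C@H]2CC[C@]1(C)O | intermediate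
19 | (4S,5S,8S,9S,10R,13S)-8,18-dihydroxylabdan-15-yl hydrogen malonate (CNP0324566.1) | C[C@H](CCOC(=O)CC(=O)O)CC[C@H]1[C@]2(C)CCC[C@](C)(CO)[C@H]2CC[C@]1(C)O | target

**Step count and risks**
Total steps: 13. Longest linear sequence: 13 steps (1 → 19).

Steps most likely to fail, with fallbacks:

1. Step 5. The silyloxymethyl group on C4 slows ionisation of the epoxide, so a Lewis-acid-induced hydride shift to a ketone, or proton loss after the first ring closure, may outrun the bicyclization. The fallback changes from cationic to radical ring closure and sets out from 7. Cp2TiCl (from Cp2TiCl2 and Mn dust, THF, rt) should open the epoxide homolytically to the C4 radical, which closes rings A and B and ends by β-hydride loss as the exocyclic alkene tert-butyl 3-hydroxy-18-[tert-butyl(diphenyl)silyl]oxy-14,15,16-trinorlabd-8(17)-en-13-oate F1. Here the C4 configuration rests on the chair preference for an equatorial CH2OSi group. CF3CO2H in CH2Cl2 at 0 °C should then protonate C17 and let the ester oxygen capture the C8 cation with loss of isobutene, which comes back to the route at 8.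

2. Step 2. Oxidation may occur at an internal allylic position, run on to the enal, or stall at low conversion. The fallback builds the (E)-hydroxymethyl terminus by chain degradation and olefination and sets out from 4. NBS in aqueous THF at 0 °C should give the terminal bromohydrin tert-butyl (4E,8E)-12-bromo-13-hydroxy-5,9,13-trimethyltetradeca-4,8-dienoate F2. K2CO3 in MeOH closes it to the terminal epoxide tert-butyl (4E,8E)-11-(3,3-dimethyloxiran-2-yl)-5,9-dimethylundeca-4,8-dienoate F3. Periodic acid in aqueous THF cleaves this to the aldehyde tert-butyl (4E,8E)-5,9-dimethyl-12-oxododeca-4,8-dienoate F4. A Wittig reaction with 2-(triphenylphosphoranylidene)propanal gives the (E)-enal tert-butyl (4E,8E,12E)-5,9,13-trimethyl-14-oxotetradeca-4,8,12-trienoate F5. Luche reduction (NaBH4, CeCl3, MeOH) comes back to the route at 5.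

3. Step 10. Carbometalation may be incomplete next to the bulky aluminium alkoxide, the alkenyl–aluminium bond may be protonated before capture, or methyl or butyl may transfer to formaldehyde in place of the alkenyl group. The fallback builds the same allylic alcohol by carbonyl olefination and sets out from 10. MeLi (THF, −78 °C) should give the hydroxy methyl ketone (4S,5S,8S,9S,10R)-8-hydroxy-18-[tert-butyl(diphenyl)silyl]oxy-14,15-dinorlabdan-13-one F6. A Horner–Wadsworth–Emmons reaction with triethyl phosphonoacetate and NaH in THF gives the enoate ethyl (4S,5S,8S,9S,10R,13E)-8-hydroxy-18-[tert-butyl(diphenyl)silyl]oxylabd-13-en-15-oate F7, from which any (Z)-isomer is removed by chromatography. DIBAL-H (CH2Cl2, −78 °C) comes back to the route at 16.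

**Further compounds**
F1 | step 5 | tert-butyl 3-hydroxy-18-[tert-butyl(diphenyl)silyl]oxy-14,15,16-trinorlabd-8(17)-en-13-oate (ring configuration as in 8) | CC(C)(C)OC(=O)CC[C@H]1[C@]2(C)CC[C@@H](O)[C@](C)(CO[Si](c3ccccc3)(c3ccccc3)C(C)(C)C)[C@H]2CCC1=C
F2 | step 2 | tert-butyl (4E,8E)-12-bromo-13-hydroxy-5,9,13-trimethyltetradeca-4,8-dienoate (racemic) | CC(C)(O)C(Br)CC/C(C)=C/CC/C(C)=C/CCC(=O)OC(C)(C)C
F3 | step 2 | tert-butyl (4E,8E)-11-(3,3-dimethyloxiran-2-yl)-5,9-dimethylundeca-4,8-dienoate (racemic) | CC1(C)OC1CC/C(C)=C/CC/C(C)=C/CCC(=O)OC(C)(C)C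
F4 | step 2 | tert-butyl (4E,8E)-5,9-dimethyl-12-oxododeca-4,8-dienoate | O=CCC/C(C)=C/CC/C(C)=C/CCC(=O)OC(C)(C)C
F5 | step 2 | tert-butyl (4E,8E,12E)-5,9,13-trimethyl-14-oxotetradeca-4,8,12-trienoate | O=C/C(C)=C/CC/C(C)=C/CC/C(C)=C/CCC(=O)OC(C)(C)C
F6 | step 10 | (4S,5S,8S,9S,10R)-8-hydroxy-18-[tert-butyl(diphenyl)silyl]oxy-14,15-dinorlabdan-13-one | CC(=O)CC[C@H]1[C@]2(C)CCC[C@](C)(CO[Si](c3ccccc3)(c3ccccc3)C(C)(C)C)[C@H]2CC[C@]1(C)O
F7 | step 10 | ethyl (4S,5S,8S,9S,10R,13E)-8-hydroxy-18-[tert-butyl(diphenyl)silyl]oxylabd-13-en-15-oate | CCOC(=O)/C=C(\C)CC[C@H]1[C@]2(C)CCC[C@](C)(CO[Si](c3ccccc3)(c3ccccc3)C(C)(C)C)[C@H]2CC[C@]1(C)O
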